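**Plan**
1. Numbering: pyrrole N1, aminal CH C6, N7, urea C8, N9, quaternary aminal C10, C11–C13, lactam N14. Ring A is the pyrrole, B the pyrazinone, C the pyrrolidine, D the imidazolidinone.
2. Cuts, in retrosynthetic order: N1–C6 (ring B); N7–C6 (ring D, taken back to a spiro hydantoin with C6 as carbonyl); C10–N9 (taken back to C10–CO2H); N14–acyl; then C10–C11 and C13–N14 (ring C).
3. Enabling feature: apart from its two ring C bonds (to C11 and N14), C10 carries one carbon (C6) and one nitrogen (N9). Both can descend from the two enantiotopic CO2Me groups of a prochiral N-acylpyrrolidine-2,2-dicarboxylate.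
4. Forward order: ring C (cycloalkylation of Boc-aminomalonate), ring A attached at N14, esterase desymmetrization, ring D (Curtius shift, urea, hydantoin), C6 reduced to the carbinolamine, ring B last (N-acyliminium ion caught by N1).
5. Stereochemistry: C10 comes from the enzyme alone and is carried on by the stereoretentive Curtius shift. C6 follows from C10, because rings B and D can only be cis-fused.

Key step: step 5

Assumption: screening of carboxylesterases (pig liver esterase isoenzymes and recombinant homologues) is taken to deliver a catalyst that cleaves the pro-R ester group of the prochiral diester. The configuration of the half-ester is to be secured by anomalous-dispersion X-ray analysis (two bromine atoms) before it is carried on.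

Step 1
Reactants: 1 dimethyl aminomalonate hydrochloride
Product: 2 dimethyl 2-[(tert-butoxycarbonyl)amino]propanedioate
Conditions: Boc2O, NaHCO3, THF–H2O, 0 °C → rt
Reagents that add atoms: di-tert-butyl dicarbonate, CC(C)(C)OC(=O)OC(=O)OC(C)(C)C
Why: Routine carbamate (Boc) protection of the amine set free by bicarbonate, which stops self-condensation of the free aminomalonate and leaves the malonate C–H as the most acidic and first alkylated site in step 2.

Step 2
Reactants: 2 dimethyl 2-[(tert-butoxycarbonyl)amino]propanedioate; 3 1,3-dibromopropane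
Product: 5 1-tert-butyl 2,2-dimethyl pyrrolidine-1,2,2-tricarboxylate, via dimethyl 2-(3-bromopropyl)-2-[(tert-butoxycarbonyl)amino]propanedioate 4 (not isolated)
Conditions: NaH (2.2 equiv), DMF, 0 → 50 °C
Reagents that add atoms: none
Why: Acylaminomalonate C-alkylation followed by 5-exo-tet N-alkylation, in which the first equivalent of hydride gives the malonate enolate that displaces one bromide and the second deprotonates the carbamate NH of 4, whose ring closure is helped by the gem-diester (Thorpe–Ingold) effect, while C2 stays prochiral.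

Step 3
Reactants: 5 1-tert-butyl 2,2-dimethyl pyrrolidine-1,2,2-tricarboxylate
Product: 6 dimethyl pyrrolidine-2,2-dicarboxylate hydrochloride
Conditions: HCl (4 M in 1,4-dioxane), rt
Reagents that add atoms: hydrogen chloride, Cl
Why: Anhydrous acidolysis of the tert-butyl carbamate leaves the methyl esters intact and delivers the amine as a storable salt.

Step 4
Reactants: 6 dimethyl pyrrolidine-2,2-dicarboxylate hydrochloride; 7 4,5-dibromo-1H-pyrrole-2-carboxylic acid
Product: 9 dimethyl 1-(4,5-dibromo-1H-pyrrole-2-carbonyl)pyrrolidine-2,2-dicarboxylate, via 4,5-dibromo-1H-pyrrole-2-carbonyl chloride 8 (not isolated)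
Conditions: 7, (COCl)2, cat. DMF, CH2Cl2, rt, evaporate; then 6, pyridine–CH2Cl2, 0 → 40 °C
Reagents that add atoms: oxalyl chloride, O=C(Cl)C(=O)Cl (its chlorine stands only in intermediate 8, not in 9)
Why: Vilsmeier-type chlorination of the acid and Schotten–Baumann-type N-acylation in pyridine, where an acid chloride is chosen because the amine is hindered and made weakly basic by two geminal esters, and the weak base leaves the pyrrole NH protonated so that self-acylation of 8 stays slow.

Step 5
Reactants: 9 dimethyl 1-(4,5-dibromo-1H-pyrrole-2-carbonyl)pyrrolidine-2,2-dicarboxylate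
Product: 10 (2S)-1-(4,5-dibromo-1H-pyrrole-2-carbonyl)-2-(methoxycarbonyl)pyrrolidine-2-carboxylic acid
Conditions: pig liver esterase (isoenzyme chosen by screening), 0.1 M phosphate buffer pH 7.5, DMSO (10 % v/v), 25 °C, pH-stat (1 M NaOH); then 1 M HCl to pH 3, 0 °C, EtOAc
Reagents that add atoms: water, O
Why: The active-site serine of the carboxylesterase (Ser–His–Glu triad, oxyanion hole) attacks one methoxycarbonyl group of 9, methanol leaves, and water cleaves the acyl-enzyme to release the carboxylate of 10. The closest known reaction type is the pig-liver-esterase desymmetrization of prochiral α,α-disubstituted malonic diesters, α-acylamino-α-alkyl cases included, to quaternary half-esters. No ring is closed and no skeletal bond is formed. The one new stereocentre, C2 (the later C10), is controlled only by the chiral binding pocket, which has to place the flat, lipophilic dibromopyrrolylcarbonyl group on N1 and the small ring methylene C3 in different sub-sites, so that only the pro-R ester reaches the serine. The step needs enantiotopic-group selectivity and a stop after one hydrolysis: the large difference in size and polarity between the two other substituents on C2 secures the first, and the negative charge of the product, which such esterases bind poorly, secures the second. Near-neutral pH and 25 °C keep uncatalysed hydrolysis and decarboxylation of the aminomalonic half-acid slow, and the amide and the C–Br bonds are not touched.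

Step 6
Reactants: 10 (2S)-1-(4,5-dibromo-1H-pyrrole-2-carbonyl)-2-(methoxycarbonyl)pyrrolidine-2-carboxylic acid; 11 2,4-dimethoxybenzylamine
Product: 15 (5R)-6-(4,5-dibromo-1H-pyrrole-2-carbonyl)-3-(2,4-dimethoxybenzyl)-1,3,6-triazaspiro[4.4]nonane-2,4-dione, via methyl (2S)-2-(azidocarbonyl)-1-(4,5-dibromo-1H-pyrrole-2-carbonyl)pyrrolidine-2-carboxylate 12 (not isolated), via methyl (2S)-1-(4,5-dibromo-1H-pyrrole-2-carbonyl)-2-isocyanatopyrrolidine-2-carboxylate 13 (not isolated), via methyl (2R)-1-(4,5-dibromo-1H-pyrrole-2-carbonyl)-2-{[(2,4-dimethoxybenzyl)carbamoyl]amino}pyrrolidine-2-carboxylate 14 (not isolated)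
Conditions: DPPA, Et3N, 1,4-dioxane, rt then 80 °C; 11, rt; DBU, 60 °C
Reagents that add atoms: diphenylphosphoryl azide, [N-]=[N+]=NP(=O)(Oc1ccccc1)Oc1ccccc1
Why: The Curtius rearrangement (concerted 1,2-shift with retention at the migrating quaternary carbon, known for esterase-derived malonic half-esters and for N-acylamino acids, which give gem-diamino derivatives) turns the carboxyl group into N9, the amine adds to the isocyanate, and base closes the urea on the neighbouring ester by 5-exo-trig acyl substitution (ureido-ester route to hydantoins), the benzyl group on N7 being there so that the hydantoin has no acidic imide NH in step 7.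

Step 7
Reactants: 15 (5R)-6-(4,5-dibromo-1H-pyrrole-2-carbonyl)-3-(2,4-dimethoxybenzyl)-1,3,6-triazaspiro[4.4]nonane-2,4-dione
Product: 16 (5R)-6-(4,5-dibromo-1H-pyrrole-2-carbonyl)-3-(2,4-dimethoxybenzyl)-4-hydroxy-1,3,6-triazaspiro[4.4]nonan-2-one (both C4 epimers)
Conditions: NaBH4, MeOH–THF, −10 → 0 °C; aq. NH4Cl
Reagents that add atoms: none
Why: Borohydride reduction of an imide-type carbonyl to the hydroxylactam level, since in an N3-alkylhydantoin C4=O (the later C6) is the only carbonyl that is neither a urea nor a pyrrole-conjugated amide, it is further activated by the α-acylamino group, and no unreactive imide anion can form; the carbinol centre arises as an epimer mixture, which does not matter because it becomes planar in step 8.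

Step 8
Reactants: 16 (5R)-6-(4,5-dibromo-1H-pyrrole-2-carbonyl)-3-(2,4-dimethoxybenzyl)-4-hydroxy-1,3,6-triazaspiro[4.4]nonan-2-one
Product: 18 (6S,10R)-dibromophakellstatin, via (6S,10R)-N7-(2,4-dimethoxybenzyl)dibromophakellstatin 17 (not isolated)
Conditions: TFA–CH2Cl2 (1:4), 0 °C → rt; then anisole, neat TFA, 45 °C
Reagents that add atoms: none
Why: Intramolecular amidoalkylation through an N-acyliminium ion, in which acid ionises the C6–OH bond and pyrrole N1, held by the N14 acyl tether on the N14 face of ring D, closes the six-membered ring B so that C6 can only become S (rings B and D cis-fused, H6 syn to C11), after which the electron-rich benzyl group leaves N7 by SN1 acidolysis and is caught by anisole.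

**Compound list**
1 | dimethyl aminomalonate hydrochloride | COC(=O)C(N)C(=O)OC.Cl | starting material
2 | dimethyl 2-[(tert-butoxycarbonyl)amino]propanedioate | COC(=O)C(NC(=O)OC(C)(C)C)C(=O)OC | intermediate
3 | 1,3-dibromopropane | BrCCCBr | starting material
4 | dimethyl 2-(3-bromopropyl)-2-[(tert-butoxycarbonyl)amino]propanedioate | COC(=O)C(CCCBr)(NC(=O)OC(C)(C)C)C(=O)OC | intermediate
5 | 1-tert-butyl 2,2-dimethyl pyrrolidine-1,2,2-tricarboxylate | COC(=O)C1(C(=O)OC)CCCN1C(=O)OC(C)(C)C | intermediate
6 | dimethyl pyrrolidine-2,2-dicarboxylate hydrochloride | COC(=O)C1(C(=O)OC)CCCN1.Cl | intermediate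
7 | 4,5-dibromo-1H-pyrrole-2-carboxylic acid | OC(=O)c1cc(Br)c(Br)[nH]1 | starting material
8 | 4,5-dibromo-1H-pyrrole-2-carbonyl chloride | ClC(=O)c1cc(Br)c(Br)[nH]1 | intermediate
9 | dimethyl 1-(4,5-dibromo-1H-pyrrole-2-carbonyl)pyrrolidine-2,2-dicarboxylate | COC(=O)C1(C(=O)OC)CCCN1C(=O)c1cc(Br)c(Br)[nH]1 | intermediate
10 | (2S)-1-(4,5-dibromo-1H-pyrrole-2-carbonyl)-2-(methoxycarbonyl)pyrrolidine-2-carboxylic acid | COC(=O)[C@@]1(C(=O)O)CCCN1C(=O)c1cc(Br)c(Br)[nH]1 | intermediate
11 | 2,4-dimethoxybenzylamine | NCc1ccc(OC)cc1OC | starting material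
12 | methyl (2S)-2-(azidocarbonyl)-1-(4,5-dibromo-1H-pyrrole-2-carbonyl)pyrrolidine-2-carboxylate | COC(=O)[C@@]1(C(=O)N=[N+]=[N-])CCCN1C(=O)c1cc(Br)c(Br)[nH]1 | intermediate
13 | methyl (2S)-1-(4,5-dibromo-1H-pyrrole-2-carbonyl)-2-isocyanatopyrrolidine-2-carboxylate | COC(=O)[C@@]1(N=C=O)CCCN1C(=O)c1cc(Br)c(Br)[nH]1 | intermediate
14 | methyl (2R)-1-(4,5-dibromo-1H-pyrrole-2-carbonyl)-2-{[(2,4-dimethoxybenzyl)carbamoyl]amino}pyrrolidine-2-carboxylate (same spatial arrangement as 13; the descriptor changes by priority only) | COC(=O)[C@@]1(NC(=O)NCc2ccc(OC)cc2OC)CCCN1C(=O)c1cc(Br)c(Br)[nH]1 | intermediate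
15 | (5R)-6-(4,5-dibromo-1H-pyrrole-2-carbonyl)-3-(2,4-dimethoxybenzyl)-1,3,6-triazaspiro[4.4]nonane-2,4-dione | O=C2[C@@]1(NC(=O)N2Cc3ccc(OC)cc3OC)CCCN1C(=O)c4cc(Br)c(Br)[nH]4 | intermediate
16 | (5R)-6-(4,5-dibromo-1H-pyrrole-2-carbonyl)-3-(2,4-dimethoxybenzyl)-4-hydroxy-1,3,6-triazaspiro[4.4]nonan-2-one, both C4 epimers | OC2[C@@]1(NC(=O)N2Cc3ccc(OC)cc3OC)CCCN1C(=O)c4cc(Br)c(Br)[nH]4 | intermediate
17 | (6S,10R)-N7-(2,4-dimethoxybenzyl)dibromophakellstatin (tetracycle 18 with the benzyl group on urea nitrogen N7) | O=C1N(Cc4ccc(OC)cc4OC)[C@H]2n3c(cc(Br)c3Br)C(=O)N3CCC[C@]23N1 | intermediate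
18 | (6S,10R)-dibromophakellstatin | O=C1N[C@H]2n3c(cc(Br)c3Br)C(=O)N3CCC[C@]23N1 | target

**Step count**
Total step count: 8. Longest linear sequence: 8 steps (1 → 18). Acid 7 and amine 11 enter without steps of their own.

**Steps most likely to fail**

Step 5. The bulky, sparingly soluble substrate may turn over slowly. It may also bind in two orientations, which would give low enantiotopic-group selectivity or a preference for the pro-S ester. Uncatalysed hydrolysis, which the neighbouring pyrrole NH may assist, could erode the enantiomeric purity.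
- Fallback (from 9, back at 10): the two esters are differentiated chemically instead of enzymatically.
- Controlled saponification of 9 with KOH in MeOH–THF at 0 °C should give the racemic half-ester F1.
- F1 is resolved by fractional crystallisation of the 1-phenylethylammonium salt F2. The amine enantiomer that crystallises with the (2S)-acid is taken, as established on the first run. Cold dilute acid then sets 10 free.
- The (2R)-half-ester F3 left in the mother liquor is not lost, because esterification (MeOH, EDC, DMAP) returns it to prochiral 9.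

Step 7. Hydride addition may be slow at a carbonyl flanked by the spiro centre. The carbinolamine may also ring-open under the basic conditions, with over-reduction of the chain form.
- Fallback (from 10, back at 18): C6 is taken from the ester to the aldehyde level before ring D exists, with no group on N7.
- 10 is carried to isocyanate 13 as in step 6 (DPPA, Et3N, dioxane, rt then 80 °C), and NH3 in dioxane at 0 °C gives the primary urea ester F4.
- LiBH4 in THF at 0 °C reduces the activated ester to the primary alcohol F5.
- Dess–Martin periodinane in CH2Cl2 gives the aldehyde F6, which should be obtained as its ring tautomer, the carbinolamine F7.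
- TFA in CH2Cl2 closes the last ring to 18.

Step 8. Acidolysis of the N7–benzyl bond may be sluggish. Forcing conditions could then bring loss or migration of bromine on the pyrrole, or reopening of the C6 aminal with capture by the scavenger.
- Fallback (from 16, back at 18): ring closure and deprotection are separated, and the benzyl group is removed by oxidation instead of acid.
- 16 is treated only with TFA–CH2Cl2 at rt, and 17 is isolated.
- Ceric ammonium nitrate in MeCN–H2O at 0 °C oxidises the electron-rich arene by single-electron transfer, and the resulting N7 hemiaminal collapses to 18. The electron-poor dibromoacylpyrrole is the harder ring to oxidise.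
- No new compound is made (F0).

**Further compounds**
F1 | step 5 | rac-1-(4,5-dibromo-1H-pyrrole-2-carbonyl)-2-(methoxycarbonyl)pyrrolidine-2-carboxylic acid | COC(=O)C1(C(=O)O)CCCN1C(=O)c1cc(Br)c(Br)[nH]1
F2 | step 5 | 1-phenylethylammonium (2S)-1-(4,5-dibromo-1H-pyrrole-2-carbonyl)-2-(methoxycarbonyl)pyrrolidine-2-carboxylate (configuration of the amine not encoded in the SMILES) | COC(=O)[C@@]1(C(=O)[O-])CCCN1C(=O)c1cc(Br)c(Br)[nH]1.CC([NH3+])c1ccccc1
F3 | step 5 | (2R)-1-(4,5-dibromo-1H-pyrrole-2-carbonyl)-2-(methoxycarbonyl)pyrrolidine-2-carboxylic acid | COC(=O)[C@]1(C(=O)O)CCCN1C(=O)c1cc(Br)c(Br)[nH]1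
F4 | step 7 | methyl (2R)-2-(carbamoylamino)-1-(4,5-dibromo-1H-pyrrole-2-carbonyl)pyrrolidine-2-carboxylate | COC(=O)[C@@]1(NC(N)=O)CCCN1C(=O)c1cc(Br)c(Br)[nH]1
F5 | step 7 | 1-[(2R)-1-(4,5-dibromo-1H-pyrrole-2-carbonyl)-2-(hydroxymethyl)pyrrolidin-2-yl]urea | OC[C@@]1(NC(N)=O)CCCN1C(=O)c1cc(Br)c(Br)[nH]1
F6 | step 7 | 1-[(2R)-1-(4,5-dibromo-1H-pyrrole-2-carbonyl)-2-formylpyrrolidin-2-yl]urea | O=C[C@@]1(NC(N)=O)CCCN1C(=O)c1cc(Br)c(Br)[nH]1
F7 | step 7 | (5R)-6-(4,5-dibromo-1H-pyrrole-2-carbonyl)-4-hydroxy-1,3,6-triazaspiro[4.4]nonan-2-one | OC2[C@@]1(NC(=O)N2)CCCN1C(=O)c3cc(Br)c(Br)[nH]3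
F0 | step 8 | none | none
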